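**Retrosynthetic overview**
1. Target 22 ⇐ triol 21 (the two primary OH groups acylated last) ⇐ bis-silyl ether 20.
2. 20 ⇐ epoxy alcohol 17 by reductive 1,3-transposition (OMs → I, then Zn), which makes the (E)-alkene and unmasks the (R)-tertiary alcohol; its C–O stereocentre comes from a Sharpless epoxidation.
3. 17 ⇐ key C–C bond (side-chain CH2–CH(OH)) by indium Barbier carbonyl allylation of epoxy aldehyde 15 (fragment B) with allylic bromide 9 (fragment A).
4. 9 ⇐ (R)-cyclohex-3-ene-1-carboxylic acid 1 (iodolactonisation/elimination, lactone → 2-substituted allylsilane, oxidation to the enone, Morita–Baylis–Hillman hydroxymethylation, bromodesilylation); 15 ⇐ prenyl acetate 10 (SeO2 oxidation, Sharpless epoxidation).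
5. Rings: the carbocycle is carried intact from 1 and no ring is constructed; the lactone bridge (step 1) and the oxirane (step 11) are temporary and are opened in steps 3 and 15.

Assumption: (R)-(+)-cyclohex-3-ene-1-carboxylic acid, sold as the resolved enantiomer of a bulk racemate, is taken as a cheap commercial starting material. (TBS = tert-butyldimethylsilyl.)

**Route**

Step 1
Reactants: 1 (R)-cyclohex-3-ene-1-carboxylic acid
Product: 2 (1R,4R,5R)-4-iodo-6-oxabicyclo[3.2.1]octan-7-one
Conditions: I2, NaHCO3, THF/H2O, 0 °C → rt, dark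
Reagents that add atoms: iodine [I][I]
Why: Iodolactonisation, in which the carboxylate opens the iodonium ion by anti addition to give the kinetic bridged γ-lactone, so the future ketone oxygen is placed 1,3 and cis to the carboxyl carbon under control of the untouched stereocentre.

Step 2
Reactants: 2 (1R,4R,5R)-4-iodo-6-oxabicyclo[3.2.1]octan-7-one
Product: 3 (1R,5R)-6-oxabicyclo[3.2.1]oct-3-en-7-one
Conditions: DBU, toluene, 110 °C
Reagents that add atoms: none
Why: E2 dehydroiodination can only go away from the bridgehead (Bredt's rule), giving the allylic lactone with both stereocentres intact.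

Step 3
Reactants: 3 (1R,5R)-6-oxabicyclo[3.2.1]oct-3-en-7-one
Product: 5 (1R,5R)-5-[3-(trimethylsilyl)prop-1-en-2-yl]cyclohex-2-en-1-ol, via bis(silylmethyl) carbinol 4 (not isolated)
Conditions: Me3SiCH2MgCl (4 equiv), CeCl3 (4 equiv), THF, −78 °C → rt; aq. NH4Cl; then SiO2, CH2Cl2, rt
Reagents that add atoms: (trimethylsilyl)methylmagnesium chloride C[Si](C)(C)C[Mg]Cl
Why: Double carbonyl addition of the non-basic reagent Me3SiCH2CeCl2 to the lactone followed by Peterson elimination of the β-hydroxysilane gives the 2-substituted allylsilane without enolising the ring stereocentre.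

Step 4
Reactants: 5 (1R,5R)-5-[3-(trimethylsilyl)prop-1-en-2-yl]cyclohex-2-en-1-ol
Product: 6 (5R)-5-[3-(trimethylsilyl)prop-1-en-2-yl]cyclohex-2-en-1-one
Conditions: MnO2 (15 equiv), CH2Cl2, rt
Reagents that add atoms: none
Why: Chemoselective allylic alcohol oxidation gives the enone and leaves the single ring stereocentre (5R), which is β to the carbonyl and not epimerisable.

Step 5
Reactants: 6 (5R)-5-[3-(trimethylsilyl)prop-1-en-2-yl]cyclohex-2-en-1-one
Product: 7 (5R)-2-(hydroxymethyl)-5-[3-(trimethylsilyl)prop-1-en-2-yl]cyclohex-2-en-1-one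
Conditions: 37% aq. CH2O (2 equiv), DMAP (0.2 equiv), THF/H2O 1:1, rt
Reagents that add atoms: formaldehyde C=O
Why: Morita–Baylis–Hillman reaction (DMAP conjugate addition, intermolecular aldol of the enolate with formaldehyde, loss of DMAP) places the CH2OH group regiospecifically on the enone α-carbon.

Step 6
Reactants: 7 (5R)-2-(hydroxymethyl)-5-[3-(trimethylsilyl)prop-1-en-2-yl]cyclohex-2-en-1-one
Product: 8 (5R)-2-[(TBS-oxy)methyl]-5-[3-(trimethylsilyl)prop-1-en-2-yl]cyclohex-2-en-1-one
Conditions: TBSCl, imidazole, CH2Cl2, 0 °C → rt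
Reagents that add atoms: tert-butyldimethylsilyl chloride CC(C)(C)[Si](C)(C)Cl
Why: Silyl ether protection of the primary allylic alcohol, so that it survives the halide, sulfonylation and zinc steps.

Step 7
Reactants: 8 (5R)-2-[(TBS-oxy)methyl]-5-[3-(trimethylsilyl)prop-1-en-2-yl]cyclohex-2-en-1-one
Product: 9 (5R)-5-(3-bromoprop-1-en-2-yl)-2-[(TBS-oxy)methyl]cyclohex-2-en-1-one
Conditions: NBS (1.05 equiv), CH2Cl2, −78 → −20 °C, dark
Reagents that add atoms: N-bromosuccinimide O=C1CCC(=O)N1Br
Why: Electrophilic bromodesilylation (SE2') of the allylsilane, in which bromine adds to the terminal carbon and the β-silyl cation loses silicon, while the electron-poor enone alkene does not react.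

Step 8
Reactants: 10 3-methylbut-2-en-1-yl acetate (prenyl acetate)
Product: 11 (2E)-4-hydroxy-3-methylbut-2-en-1-yl acetate
Conditions: SeO2 (0.1 equiv), t-BuOOH (2 equiv), salicylic acid (0.1 equiv), CH2Cl2, rt
Reagents that add atoms: tert-butyl hydroperoxide CC(C)(C)OO (oxygen relayed by SeO2, O=[Se]=O)
Why: SeO2-catalysed allylic oxidation (ene reaction then [2,3]-sigmatropic shift) hydroxylates selectively the methyl group trans to the acetoxymethyl chain, giving the E allylic alcohol.

Step 9
Reactants: 11 (2E)-4-hydroxy-3-methylbut-2-en-1-yl acetate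
Product: 12 (2E)-4-(TBS-oxy)-3-methylbut-2-en-1-yl acetate
Conditions: TBSCl, imidazole, CH2Cl2, 0 °C → rt
Reagents that add atoms: tert-butyldimethylsilyl chloride CC(C)(C)[Si](C)(C)Cl
Why: Silylation of the free primary alcohol differentiates the two termini.

Step 10
Reactants: 12 (2E)-4-(TBS-oxy)-3-methylbut-2-en-1-yl acetate
Product: 13 (2E)-4-(TBS-oxy)-3-methylbut-2-en-1-ol
Conditions: K2CO3 (0.2 equiv), MeOH, 0 °C → rt
Reagents that add atoms: none
Why: Base-catalysed transesterification removes the acetate without touching the silyl ether or the alkene geometry.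

Step 11
Reactants: 13 (2E)-4-(TBS-oxy)-3-methylbut-2-en-1-ol
Product: 14 [(2S,3S)-3-[(TBS-oxy)methyl]-3-methyloxiran-2-yl]methanol
Conditions: Ti(OiPr)4 (0.1 equiv), L-(+)-diethyl tartrate (0.12 equiv), t-BuOOH (2 equiv, in decane), 4 Å MS, CH2Cl2, −20 °C
Reagents that add atoms: tert-butyl hydroperoxide CC(C)(C)OO
Why: Sharpless asymmetric epoxidation, where L-(+)-tartrate delivers oxygen to the same face as in geraniol → (2S,3S)-epoxygeraniol, setting the quaternary C–O centre (3S) that becomes the (R)-carbinol of the target.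

Step 12
Reactants: 14 [(2S,3S)-3-[(TBS-oxy)methyl]-3-methyloxiran-2-yl]methanol
Product: 15 (2R,3S)-3-[(TBS-oxy)methyl]-3-methyloxirane-2-carbaldehyde
Conditions: TEMPO (0.1 equiv), PhI(OAc)2 (1.2 equiv), CH2Cl2, rt
Reagents that add atoms: none
Why: Oxoammonium (TEMPO) oxidation of the primary alcohol stops at the aldehyde under near-neutral conditions, and any epimerisation at C2 is harmless because that centre is destroyed in step 15.

Step 13
Reactants: 9 (5R)-5-(3-bromoprop-1-en-2-yl)-2-[(TBS-oxy)methyl]cyclohex-2-en-1-one (fragment A, 1.2 equiv); 15 (2R,3S)-3-[(TBS-oxy)methyl]-3-methyloxirane-2-carbaldehyde (fragment B)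
Product: 17 (5R)-2-[(TBS-oxy)methyl]-5-(4-hydroxy-4-{(2S,3S)-3-[(TBS-oxy)methyl]-3-methyloxiran-2-yl}but-1-en-2-yl)cyclohex-2-en-1-one (both carbinol epimers), via allylindium bromide 16 (not isolated)
Conditions: In powder (1.5 equiv), THF/H2O 1:1, rt
Reagents that add atoms: none
Why: Barbier-type carbonyl allylation (the key fragment union), in which the allylindium bromide R–InBr2 formed in situ adds to the aldehyde in preference to the enone ketone and the oxirane; the new carbinol centre forms unselectively but is erased in step 15.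

Step 14
Reactants: 17 Barbier adduct (both carbinol epimers)
Product: 18 methanesulfonate of 17 (OMs in place of the secondary OH; both epimers)
Conditions: MsCl, Et3N, CH2Cl2, 0 °C
Reagents that add atoms: methanesulfonyl chloride CS(=O)(=O)Cl
Why: Sulfonylation of the only free hydroxyl turns it into a leaving group next to the oxirane.

Step 15
Reactants: 18 methanesulfonate of 17
Product: 20 (5R)-2-[(TBS-oxy)methyl]-5-[(4E,6R)-7-(TBS-oxy)-6-hydroxy-6-methylhepta-1,4-dien-2-yl]cyclohex-2-en-1-one, via epoxy iodide 19 (not isolated)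
Conditions: NaI (10 equiv), Zn dust (20 equiv), 2-butanone, 80 °C
Reagents that add atoms: none
Why: Finkelstein substitution followed by zinc-mediated reductive opening of the epoxy iodide (1,3-transposition) converges both epimers to the alkene, E because the chain avoids the quaternary carbon, and frees the tertiary alcohol with its C–O bond unbroken (retention, 6R).

Step 16
Reactants: 20 bis-silyl ether
Product: 21 (5R)-5-[(4E,6R)-6,7-dihydroxy-6-methylhepta-1,4-dien-2-yl]-2-(hydroxymethyl)cyclohex-2-en-1-one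
Conditions: HF·pyridine, pyridine, THF, 0 °C → rt
Reagents that add atoms: none
Why: Buffered fluoride desilylation removes both primary silyl ethers without ionising the tertiary allylic alcohol or disturbing the enone.

Step 17
Reactants: 21 triol
Product: 22 (5R)-5-[(4E,6R)-6-hydroxy-7-(isobutyryloxy)-6-methylhepta-1,4-dien-2-yl]-2-[(isobutyryloxy)methyl]cyclohex-2-en-1-one (target)
Conditions: isobutyryl chloride (2.4 equiv), pyridine, CH2Cl2, −20 → 0 °C
Reagents that add atoms: isobutyryl chloride CC(C)C(=O)Cl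
Why: Selective O-acylation of the two primary alcohols, since the hindered tertiary allylic alcohol does not react with an acid chloride and pyridine in the absence of a nucleophilic catalyst.

**Compound list**
1 | (R)-cyclohex-3-ene-1-carboxylic acid | OC(=O)[C@H]1CC=CCC1 | starting material
2 | (1R,4R,5R)-4-iodo-6-oxabicyclo[3.2.1]octan-7-one | O=C1O[C@@H]2C[C@H]1CC[C@H]2I | intermediate
3 | (1R,5R)-6-oxabicyclo[3.2.1]oct-3-en-7-one | O=C1O[C@@H]2C[C@H]1CC=C2 | intermediate
4 | (1R,5R)-5-[2-hydroxy-1,3-bis(trimethylsilyl)propan-2-yl]cyclohex-2-en-1-ol (not isolated) | O[C@@H]1C[C@@H](CC=C1)C(O)(C[Si](C)(C)C)C[Si](C)(C)C | intermediate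
5 | (1R,5R)-5-[3-(trimethylsilyl)prop-1-en-2-yl]cyclohex-2-en-1-ol | O[C@@H]1C[C@@H](CC=C1)C(=C)C[Si](C)(C)C | intermediate
6 | (5R)-5-[3-(trimethylsilyl)prop-1-en-2-yl]cyclohex-2-en-1-one | O=C1C[C@@H](CC=C1)C(=C)C[Si](C)(C)C | intermediate
7 | (5R)-2-(hydroxymethyl)-5-[3-(trimethylsilyl)prop-1-en-2-yl]cyclohex-2-en-1-one | O=C1C[C@@H](CC=C1CO)C(=C)C[Si](C)(C)C | intermediate
8 | (5R)-2-[(TBS-oxy)methyl]-5-[3-(trimethylsilyl)prop-1-en-2-yl]cyclohex-2-en-1-one | O=C1C[C@@H](CC=C1CO[Si](C)(C)C(C)(C)C)C(=C)C[Si](C)(C)C | intermediate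
9 | (5R)-5-(3-bromoprop-1-en-2-yl)-2-[(TBS-oxy)methyl]cyclohex-2-en-1-one | O=C1C[C@@H](CC=C1CO[Si](C)(C)C(C)(C)C)C(=C)CBr | intermediate
10 | 3-methylbut-2-en-1-yl acetate (prenyl acetate) | CC(=O)OCC=C(C)C | starting material
11 | (2E)-4-hydroxy-3-methylbut-2-en-1-yl acetate | CC(=O)OC/C=C(\C)CO | intermediate
12 | (2E)-4-(TBS-oxy)-3-methylbut-2-en-1-yl acetate | CC(=O)OC/C=C(\C)CO[Si](C)(C)C(C)(C)C | intermediate
13 | (2E)-4-(TBS-oxy)-3-methylbut-2-en-1-ol | OC/C=C(\C)CO[Si](C)(C)C(C)(C)C | intermediate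
14 | [(2S,3S)-3-[(TBS-oxy)methyl]-3-methyloxiran-2-yl]methanol | OC[C@@H]1O[C@@]1(C)CO[Si](C)(C)C(C)(C)C | intermediate
15 | (2R,3S)-3-[(TBS-oxy)methyl]-3-methyloxirane-2-carbaldehyde | O=C[C@@H]1O[C@@]1(C)CO[Si](C)(C)C(C)(C)C | intermediate
16 | allylindium bromide from 9, drawn as the monomeric R–InBr2 form (not isolated) | O=C1C[C@@H](CC=C1CO[Si](C)(C)C(C)(C)C)C(=C)C[In](Br)Br | intermediate
17 | (5R)-2-[(TBS-oxy)methyl]-5-(4-hydroxy-4-{(2S,3S)-3-[(TBS-oxy)methyl]-3-methyloxiran-2-yl}but-1-en-2-yl)cyclohex-2-en-1-one, both carbinol epimers | O=C1C[C@@H](CC=C1CO[Si](C)(C)C(C)(C)C)C(=C)CC(O)[C@@H]1O[C@@]1(C)CO[Si](C)(C)C(C)(C)C | intermediate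
18 | methanesulfonate of 17 (OMs in place of the secondary OH, both epimers) | O=C1C[C@@H](CC=C1CO[Si](C)(C)C(C)(C)C)C(=C)CC(OS(C)(=O)=O)[C@@H]1O[C@@]1(C)CO[Si](C)(C)C(C)(C)C | intermediate
19 | epoxy iodide from 18 (I in place of OMs, both epimers, oxirane unchanged; not isolated) | O=C1C[C@@H](CC=C1CO[Si](C)(C)C(C)(C)C)C(=C)CC(I)[C@@H]1O[C@@]1(C)CO[Si](C)(C)C(C)(C)C | intermediate
20 | (5R)-2-[(TBS-oxy)methyl]-5-[(4E,6R)-7-(TBS-oxy)-6-hydroxy-6-methylhepta-1,4-dien-2-yl]cyclohex-2-en-1-one | O=C1C[C@@H](CC=C1CO[Si](C)(C)C(C)(C)C)C(=C)C/C=C/[C@@](C)(O)CO[Si](C)(C)C(C)(C)C | intermediate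
21 | (5R)-5-[(4E,6R)-6,7-dihydroxy-6-methylhepta-1,4-dien-2-yl]-2-(hydroxymethyl)cyclohex-2-en-1-one | O=C1C[C@@H](CC=C1CO)C(=C)C/C=C/[C@@](C)(O)CO | intermediate
22 | (5R)-5-[(4E,6R)-6-hydroxy-7-(isobutyryloxy)-6-methylhepta-1,4-dien-2-yl]-2-[(isobutyryloxy)methyl]cyclohex-2-en-1-one (CNP0536801.1) | C=C(C/C=C/[C@@](C)(O)COC(=O)C(C)C)[C@@H]1CC=C(COC(=O)C(C)C)C(=O)C1 | target

**Step count**
Total steps: 17. Longest linear sequence: 12 (steps 1–7, then 13–17); the fragment B branch is 5 steps (8–12).

**Three steps most likely to fail, with fallbacks**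

First, the reductive transposition (step 15). Iodide displacement at the hindered secondary mesylate may be slow, elimination to a conjugated diene may compete, and some Z-alkene may form. The fallback sets out from 17 and comes back at 20. Compound 17 is acylated with 1,1'-thiocarbonyldiimidazole (DMAP cat., CH2Cl2, 40 °C) to the O-(imidazol-1-ylcarbonothioyl) derivative F1. F1 is then treated with Bu3SnH and AIBN in toluene at 80 °C. The carbon radical left by C–O homolysis opens the oxirane and the resulting alkoxy radical is reduced by Bu3SnH to give 20. This replaces substitution and zinc reduction by a radical deoxygenation–fragmentation.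

Second, the fragment union (step 13). The α,β-epoxy aldehyde 15 may hydrate, epimerise or ring-open before it is allylated. The fallback sets out from 13 (with 9) and comes back at 17. Compound 13 is oxidised with MnO2 (CH2Cl2, rt) to the enal (2E)-4-(TBS-oxy)-3-methylbut-2-enal F2. F2 is coupled with 9 under the same indium conditions to the dienyl carbinol F3 (both epimers). F3 is then epoxidised under Sharpless kinetic-resolution conditions (Ti(OiPr)4, L-(+)-diisopropyl tartrate, t-BuOOH, CH2Cl2, −20 °C, stopped near half conversion). Only the allylic-alcohol alkene of the matched epimer reacts, on the face that gives the oxirane configuration of 14, so 17 is obtained as one carbinol epimer. The oxirane is thus installed after the C–C bond and no epoxy aldehyde is handled; the cost is a ceiling of about half the material.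

Third, the bromodesilylation (step 7). Over-bromination or loss of regiocontrol is possible. The fallback sets out from 7 and comes back at 17. Compound 7 is protodesilylated with CF3CO2H (CH2Cl2, 0 °C, SE2' protonation) to (5R)-2-(hydroxymethyl)-5-(prop-1-en-2-yl)cyclohex-2-en-1-one F4. F4 is silylated (TBSCl, imidazole) to the silyl ether F5. The isopropenyl group of F5 is chlorinated by the ene-type reaction with Ca(OCl)2 and CO2 (CH2Cl2/H2O, 0 °C) to the allylic chloride F6. F6 is used in place of 9 in the indium coupling with 15 (NaI added) to give 17.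

**Further compounds**
F1 | step 15 | O-(imidazol-1-ylcarbonothioyl) derivative of 17 (both epimers) | O=C1C[C@@H](CC=C1CO[Si](C)(C)C(C)(C)C)C(=C)CC(OC(=S)n1ccnc1)[C@@H]1O[C@@]1(C)CO[Si](C)(C)C(C)(C)C
F2 | step 13 | (2E)-4-(TBS-oxy)-3-methylbut-2-enal | O=C/C=C(\C)CO[Si](C)(C)C(C)(C)C
F3 | step 13 | (5R)-2-[(TBS-oxy)methyl]-5-[(5E)-7-(TBS-oxy)-4-hydroxy-6-methylhepta-1,5-dien-2-yl]cyclohex-2-en-1-one (both carbinol epimers) | O=C1C[C@@H](CC=C1CO[Si](C)(C)C(C)(C)C)C(=C)CC(O)/C=C(\C)CO[Si](C)(C)C(C)(C)C
F4 | step 7 | (5R)-2-(hydroxymethyl)-5-(prop-1-en-2-yl)cyclohex-2-en-1-one | O=C1C[C@@H](CC=C1CO)C(C)=C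
F5 | step 7 | (5R)-2-[(TBS-oxy)methyl]-5-(prop-1-en-2-yl)cyclohex-2-en-1-one | O=C1C[C@@H](CC=C1CO[Si](C)(C)C(C)(C)C)C(C)=C
F6 | step 7 | (5R)-5-(3-chloroprop-1-en-2-yl)-2-[(TBS-oxy)methyl]cyclohex-2-en-1-one | O=C1C[C@@H](CC=C1CO[Si](C)(C)C(C)(C)C)C(=C)CCl
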